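Everything rests on disconnecting ring A last: its carbons C5 to C8 are annulated onto the C4a=C8a bond of a finished 2-aryl-3-oxy-4-pyranone (ring C from kojic acid, ring B by Suzuki coupling). In one light-then-heat operation an α-prenyl α-diazo ketone and methoxyacetylene are merged by Wolff rearrangement, ketene/ynol ether [2+2], 4π opening and 6π electrocyclization. The step exploits the resorcinol monoether pattern of ring A (5-OH, C6-H, 7-OMe, 8-prenyl) and the pre-existing O1–C8a bond, which leaves C4a as the only closure site and so fixes prenyl at C8. The precursor is a 6-acyl-4-pyranone whose diazo carbon bears the prenyl group, with the 3-OH and 4'-OH masked as MOM ethers.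

Key step: step 10

Remark on the chemistry: the SMILES is taken as defining the target (flavone with 3-OH, 5-OH, 4'-OH, 7-OMe and 8-prenyl); ring atoms are referred to by flavone numbering (O1, C2 to C8a), and all chiral intermediates are racemic.

Step 1
Reactants: 1 kojic acid (5-hydroxy-2-(hydroxymethyl)-4H-pyran-4-one)
Product: 2 2-bromo-3-hydroxy-6-(hydroxymethyl)-4H-pyran-4-one (6-bromokojic acid)
Conditions: NBS (1.05 equiv), MeCN, 0 °C to rt, dark
Reagents that add atoms: N-bromosuccinimide, O=C1CCC(=O)N1Br
Why: Electrophilic bromination of the enol, which behaves like a phenol and reacts at the only carbon ortho to the enolic OH (between the ring oxygen and C–OH), the site of its known Mannich and aldol reactions, while the other ring CH is not activated by the hydroxyl group.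

Step 2
Reactants: 2 2-bromo-3-hydroxy-6-(hydroxymethyl)-4H-pyran-4-one
Product: 3 2-bromo-6-(hydroxymethyl)-3-(methoxymethoxy)-4H-pyran-4-one
Conditions: MOMCl (1.1 equiv), K2CO3 (1.5 equiv), acetone, 0 °C to rt
Reagents that add atoms: chloromethyl methyl ether, COCCl
Why: Williamson-type O-alkylation in which carbonate deprotonates only the acidic enolic OH (a vinylogous carboxylic acid), so the primary alcohol should stay free for the later oxidation.

Step 3
Reactants: 3 2-bromo-6-(hydroxymethyl)-3-(methoxymethoxy)-4H-pyran-4-one; 4 4-(methoxymethoxy)phenylboronic acid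
Product: 5 6-(hydroxymethyl)-3-(methoxymethoxy)-2-[4-(methoxymethoxy)phenyl]-4H-pyran-4-one
Conditions: Pd(PPh3)4 (5 mol %), K2CO3 (2.5 equiv), 1,4-dioxane/H2O (4:1), 85 °C, argon
Reagents that add atoms: none
Why: Suzuki–Miyaura coupling at a β-bromo enone (vinylogous acyl bromide), where oxidative addition of zerovalent palladium is fast and neither the free alcohol nor the MOM acetals should interfere under aqueous carbonate.

Step 4
Reactants: 5 6-(hydroxymethyl)-3-(methoxymethoxy)-2-[4-(methoxymethoxy)phenyl]-4H-pyran-4-one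
Product: 6 5-(methoxymethoxy)-6-[4-(methoxymethoxy)phenyl]-4-oxo-4H-pyran-2-carbaldehyde
Conditions: activated MnO2 (15 equiv), CH2Cl2, rt, filtration through Celite
Reagents that add atoms: none
Why: MnO2 oxidation of an allylic-type primary alcohol (the CH2OH sits on the pyranone C=C) should stop at the aldehyde under neutral, non-aqueous conditions that spare the MOM acetals and avoid the aldehyde hydrate.

Step 5
Reactants: 6 5-(methoxymethoxy)-6-[4-(methoxymethoxy)phenyl]-4-oxo-4H-pyran-2-carbaldehyde; 7 5-bromo-2-methylpent-2-ene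
Product: 9 rac-6-(1-hydroxy-5-methylhex-4-enyl)-3-(methoxymethoxy)-2-[4-(methoxymethoxy)phenyl]-4H-pyran-4-one, via (4-methylpent-3-enyl)magnesium bromide 8 (not isolated)
Conditions: 7 (1.3 equiv), Mg turnings, cat. I2, THF, rt to 40 °C; the solution added dropwise to 6, THF, −78 °C; sat. aq. NH4Cl
Reagents that add atoms: none
Why: Grignard 1,2-addition, in which at −78 °C the aldehyde is far more electrophilic than the vinylogous ester carbonyl of the pyranone; the new carbinol centre is formed racemic on purpose because the next step oxidizes it.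

Step 6
Reactants: 9 rac-6-(1-hydroxy-5-methylhex-4-enyl)-3-(methoxymethoxy)-2-[4-(methoxymethoxy)phenyl]-4H-pyran-4-one
Product: 10 3-(methoxymethoxy)-2-[4-(methoxymethoxy)phenyl]-6-(5-methylhex-4-enoyl)-4H-pyran-4-one
Conditions: Dess–Martin periodinane (1.3 equiv), CH2Cl2, 0 °C to rt
Reagents that add atoms: none
Why: Dess–Martin oxidation of the secondary alcohol to the ketone under near-neutral conditions that should leave the trisubstituted alkene, the pyranone and the MOM groups untouched, and that removes the stereocentre.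

Step 7
Reactants: 10 3-(methoxymethoxy)-2-[4-(methoxymethoxy)phenyl]-6-(5-methylhex-4-enoyl)-4H-pyran-4-one
Product: 11 rac-3-(methoxymethoxy)-2-[4-(methoxymethoxy)phenyl]-6-[5-methyl-2-(trifluoroacetyl)hex-4-enoyl]-4H-pyran-4-one (used crude)
Conditions: LiN(SiMe3)2 (1.1 equiv), THF, −78 °C, 30 min; CF3CO2CH2CF3 (1.3 equiv), −78 °C, 10 min; brief cold 5% aq. HCl/Et2O partition
Reagents that add atoms: 2,2,2-trifluoroethyl trifluoroacetate, O=C(OCC(F)(F)F)C(F)(F)F
Why: Claisen-type C-trifluoroacetylation of the kinetic lithium enolate (first half of a detrifluoroacetylative diazo transfer), possible at one site only because the α-CH2 is the single enolizable position; the racemic centre it creates is lost in step 8.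

Step 8
Reactants: 11 rac-3-(methoxymethoxy)-2-[4-(methoxymethoxy)phenyl]-6-[5-methyl-2-(trifluoroacetyl)hex-4-enoyl]-4H-pyran-4-one
Product: 12 6-(2-diazo-5-methylhex-4-enoyl)-3-(methoxymethoxy)-2-[4-(methoxymethoxy)phenyl]-4H-pyran-4-one
Conditions: MsN3 (1.5 equiv), Et3N (1.5 equiv), H2O (1 equiv), MeCN, rt; kept cold and dark afterwards
Reagents that add atoms: methanesulfonyl azide, CS(=O)(=O)N=[N+]=[N-]
Why: Regitz-type deacylative diazo transfer, in which the activated 1,3-dicarbonyl takes the diazo group from mesyl azide and the trifluoroacetyl group leaves on the sulfonamide nitrogen, giving the α-alkyl α-diazo ketone that a simple ketone enolate would not give directly.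

Step 9
Reactants: 13 chloroacetaldehyde dimethyl acetal (2-chloro-1,1-dimethoxyethane)
Product: 15 methoxyacetylene, via sodium methoxyacetylide 14 (not isolated)
Conditions: NaNH2 (3 equiv), liquid NH3, −33 °C; cold sat. aq. NaCl, −70 °C; distilled into cold toluene, stored at −20 °C
Reagents that add atoms: none
Why: Twofold base-induced elimination (HCl, then methanol) with sodium amide in liquid ammonia, the standard preparation of alkoxyacetylenes, in which the third equivalent of base stores the volatile product as acetylide 14 until the cold quench.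

Step 10
Reactants: 12 6-(2-diazo-5-methylhex-4-enoyl)-3-(methoxymethoxy)-2-[4-(methoxymethoxy)phenyl]-4H-pyran-4-one; 15 methoxyacetylene
Product: 20 3,4'-di-O-MOM isoanhydroicaritin, via pyranyl(prenyl)ketene 16 (not isolated), via cyclobutenone 17 (not isolated), via dienylketene 18 (not isolated), via cyclohexadienone 19 (not isolated)
Conditions: 15 (8 equiv), degassed toluene (0.02 M in 12), pressure tube, blue LEDs (about 450 nm), 5–10 °C until N2 evolution ends; excess 15 purged with argon; then 90 °C in the dark
Reagents that add atoms: none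
Why: Proposed new method: blue light excites only the diazo ketone, N2 leaves with 1,2-shift of the pyranyl carbon (Wolff rearrangement, C8–C8a) to ketene 16, and the nucleophilic CH terminus of the ynol ether attacks the ketene carbonyl carbon in a [2+2] cycloaddition (C5–C6 and C7–C8) that closes the four-membered ring of 17 with OMe next to the prenyl-bearing carbon. On warming, conrotatory 4π opening breaks the C5–C8 bond reversibly to dienylketene 18, whose ketene-cis-to-pyranone isomer closes the six-membered ring A by disrotatory 6π electrocyclization of the ketene carbon onto the pyranone CH carbon (C5–C4a), and dienone 19 tautomerizes irreversibly to the chelated 5-OH phenol 20. The closest known reaction type is the Danheiser benzannulation in its photochemical Wolff variant, known for aryl, heteroaryl and vinyl diazo ketones with alkoxy- or siloxyalkynes, whereas a 4-pyranone as the ene partner is untested; its C=C bond is enol-ether-like and only weakly aromatic, so closure onto its nucleophilic carbon should cost less than closure onto a benzene ring. The quaternary centre of 17 and the sp3 centre of 19 are racemic and are erased by ring opening and by tautomerization, so no stereocontrol is required. Two regiochemical choices are needed and both are fixed by the substrate: the polarization of methoxyacetylene sets the 7-OMe/8-prenyl adjacency, and C8a carries only O1 and C4a, so the ketene can close only at C4a and the prenyl group can only end at C8. Long-wavelength light at low temperature is chosen to favour concerted migration over carbene 1,2-hydrogen shift and to leave the 2-aryl-4-pyranone chromophore unexcited.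

Step 11
Reactants: 20 3,4'-di-O-MOM isoanhydroicaritin
Product: 21 isoanhydroicaritin
Conditions: HCl (about 1 M) in MeOH/H2O (9:1), 45 °C
Reagents that add atoms: none
Why: Acid-catalysed transacetalization of both MOM ethers to methanol, during which the prenyl group should survive because it lies between 7-OMe and ring oxygen O1 with no free ortho-OH that could close a chroman.

Compound list
1 | kojic acid, 5-hydroxy-2-(hydroxymethyl)-4H-pyran-4-one | O=c1cc(CO)occ1O | starting material
2 | 2-bromo-3-hydroxy-6-(hydroxymethyl)-4H-pyran-4-one (6-bromokojic acid) | O=c1cc(CO)oc(Br)c1O | intermediate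
3 | 2-bromo-6-(hydroxymethyl)-3-(methoxymethoxy)-4H-pyran-4-one | O=c1cc(CO)oc(Br)c1OCOC | intermediate
4 | 4-(methoxymethoxy)phenylboronic acid | COCOc1ccc(B(O)O)cc1 | starting material
5 | 6-(hydroxymethyl)-3-(methoxymethoxy)-2-[4-(methoxymethoxy)phenyl]-4H-pyran-4-one | O=c1cc(CO)oc(-c2ccc(OCOC)cc2)c1OCOC | intermediate
6 | 5-(methoxymethoxy)-6-[4-(methoxymethoxy)phenyl]-4-oxo-4H-pyran-2-carbaldehyde | O=Cc1cc(=O)c(OCOC)c(-c2ccc(OCOC)cc2)o1 | intermediate
7 | 5-bromo-2-methylpent-2-ene | CC(C)=CCCBr | starting material
8 | (4-methylpent-3-enyl)magnesium bromide (solution, not isolated) | CC(C)=CCC[Mg]Br | intermediate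
9 | rac-6-(1-hydroxy-5-methylhex-4-enyl)-3-(methoxymethoxy)-2-[4-(methoxymethoxy)phenyl]-4H-pyran-4-one | CC(C)=CCCC(O)c1cc(=O)c(OCOC)c(-c2ccc(OCOC)cc2)o1 | intermediate
10 | 3-(methoxymethoxy)-2-[4-(methoxymethoxy)phenyl]-6-(5-methylhex-4-enoyl)-4H-pyran-4-one | CC(C)=CCCC(=O)c1cc(=O)c(OCOC)c(-c2ccc(OCOC)cc2)o1 | intermediate
11 | rac-3-(methoxymethoxy)-2-[4-(methoxymethoxy)phenyl]-6-[5-methyl-2-(trifluoroacetyl)hex-4-enoyl]-4H-pyran-4-one | CC(C)=CCC(C(=O)C(F)(F)F)C(=O)c1cc(=O)c(OCOC)c(-c2ccc(OCOC)cc2)o1 | intermediate
12 | 6-(2-diazo-5-methylhex-4-enoyl)-3-(methoxymethoxy)-2-[4-(methoxymethoxy)phenyl]-4H-pyran-4-one | CC(C)=CCC(=[N+]=[N-])C(=O)c1cc(=O)c(OCOC)c(-c2ccc(OCOC)cc2)o1 | intermediate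
13 | chloroacetaldehyde dimethyl acetal, 2-chloro-1,1-dimethoxyethane | COC(CCl)OC | starting material
14 | sodium methoxyacetylide (not isolated) | [Na+].[C-]#COC | intermediate
15 | methoxyacetylene | C#COC | intermediate
16 | pyranyl(prenyl)ketene, 2-{5-(methoxymethoxy)-6-[4-(methoxymethoxy)phenyl]-4-oxo-4H-pyran-2-yl}-5-methylhexa-1,4-dien-1-one (not isolated) | CC(C)=CCC(=C=O)c1cc(=O)c(OCOC)c(-c2ccc(OCOC)cc2)o1 | intermediate
17 | rac-3-methoxy-4-(3-methylbut-2-enyl)-4-{5-(methoxymethoxy)-6-[4-(methoxymethoxy)phenyl]-4-oxo-4H-pyran-2-yl}cyclobut-2-en-1-one (not isolated) | COC1=CC(=O)C1(CC=C(C)C)c1cc(=O)c(OCOC)c(-c2ccc(OCOC)cc2)o1 | intermediate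
18 | (3E)-3-methoxy-7-methyl-4-{5-(methoxymethoxy)-6-[4-(methoxymethoxy)phenyl]-4-oxo-4H-pyran-2-yl}octa-1,3,6-trien-1-one, the dienylketene with ketene and pyranone cis (not isolated) | O=C=C/C(OC)=C(/CC=C(C)C)c1cc(=O)c(OCOC)c(-c2ccc(OCOC)cc2)o1 | intermediate
19 | rac-7-methoxy-3-(methoxymethoxy)-2-[4-(methoxymethoxy)phenyl]-8-(3-methylbut-2-enyl)-4aH-chromene-4,5-dione (not isolated) | COC1=CC(=O)C2C(=O)C(OCOC)=C(c3ccc(OCOC)cc3)OC2=C1CC=C(C)C | intermediate
20 | 3,4'-di-O-MOM isoanhydroicaritin, 5-hydroxy-7-methoxy-3-(methoxymethoxy)-2-[4-(methoxymethoxy)phenyl]-8-(3-methylbut-2-enyl)-4H-chromen-4-one | COc1cc(O)c2c(=O)c(OCOC)c(-c3ccc(OCOC)cc3)oc2c1CC=C(C)C | intermediate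
21 | isoanhydroicaritin, 3,5-dihydroxy-2-(4-hydroxyphenyl)-7-methoxy-8-(3-methylbut-2-enyl)-4H-chromen-4-one | COc1cc(O)c2c(=O)c(O)c(-c3ccc(O)cc3)oc2c1CC=C(C)C | target

Total step count: 11
Longest linear sequence: 10 steps (steps 1 to 8, 10 and 11 from kojic acid; step 9 is the side branch to the alkyne)

Steps most likely to fail

Step 10. Nitrogen loss may give a free acyl carbene whose 1,2-hydrogen shift from the prenyl CH2 outruns pyranyl migration. The opened dienylketene may also drain away by 1,5-hydrogen shift from the isomer with prenyl turned inward, or the 6π closure onto the pyranone may be too slow. The fallback uses known chemistry only: ring A is taken from an acetophenone and the prenyl group is moved to C8 by a Claisen–Cope shift. No intermediate of the main line contains ring A, so the fallback branches at the very start: it sets out beside kojic acid 1, from purchased 1-(2,6-dihydroxy-4-methoxyphenyl)ethanone F1, and comes back to the route at compound 20. Mono-O-prenylation of F1 (prenyl bromide, K2CO3, acetone; the second OH stays hydrogen-bonded to the ketone) should give 1-[2-hydroxy-4-methoxy-6-(3-methylbut-2-enyloxy)phenyl]ethanone F2. Claisen–Schmidt condensation of F2 with purchased 4-(methoxymethoxy)benzaldehyde F3 (KOH, EtOH) should give (E)-1-[2-hydroxy-4-methoxy-6-(3-methylbut-2-enyloxy)phenyl]-3-[4-(methoxymethoxy)phenyl]prop-2-en-1-one F4. Algar–Flynn–Oyamada oxidation (H2O2, NaOH, MeOH, 0 °C to rt) should then give 3-hydroxy-7-methoxy-2-[4-(methoxymethoxy)phenyl]-5-(3-methylbut-2-enyloxy)-4H-chromen-4-one F5; the isolated alkene is inert to alkaline peroxide, and aurone formation is the known side path. MOMCl with i-Pr2NEt should give 7-methoxy-3-(methoxymethoxy)-2-[4-(methoxymethoxy)phenyl]-5-(3-methylbut-2-enyloxy)-4H-chromen-4-one F6. The europium-catalysed para-Claisen–Cope rearrangement (Eu(fod)3, chlorobenzene, 80 °C) should move the prenyl group from O5 through C6 to C8 and free the 5-OH, which is compound 20.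

Step 7. The amide base or the enolate may attack the electron-poor pyranone, or acylation may occur on oxygen instead of carbon, so that no clean substrate for diazo transfer forms. The fallback avoids enolate chemistry, sets out from aldehyde 6 and comes back at compound 20. Pinnick oxidation (NaClO2, NaH2PO4, 2-methyl-2-butene, t-BuOH/H2O) should give 5-(methoxymethoxy)-6-[4-(methoxymethoxy)phenyl]-4-oxo-4H-pyran-2-carboxylic acid F7. Isobutyl chloroformate and N-methylmorpholine convert it into the isobutyl carbonic mixed anhydride F8, which acylates diazomethane to 6-(diazoacetyl)-3-(methoxymethoxy)-2-[4-(methoxymethoxy)phenyl]-4H-pyran-4-one F9 (first stage of an Arndt–Eistert sequence). F9 and 15 under the conditions of step 10 should pass through pyranylketene F10, 3-methoxy-4-pyranylcyclobut-2-en-1-one F11, (E)-3-methoxy-4-pyranylbuta-1,3-dien-1-one F12 and rac-7-methoxy-3-(methoxymethoxy)-2-[4-(methoxymethoxy)phenyl]-4aH-chromene-4,5-dione F13 to 5-hydroxy-7-methoxy-3-(methoxymethoxy)-2-[4-(methoxymethoxy)phenyl]-4H-chromen-4-one F14. O-prenylation of its chelated 5-OH (prenyl bromide, K2CO3, DMF, 50 °C) gives the 5-O-prenyl ether F6 of the first fallback, and the same Eu(fod)3 Claisen–Cope shift leads to 20. This version uses the parent diazomethyl ketone, the standard substrate type of the Wolff benzannulation, which has no β-hydrogen to shift, at the price of bringing back a C6 versus C8 question in the prenyl transfer.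

Step 5. Conjugate addition of the Grignard reagent to the pyranone, or reduction of the aldehyde by β-hydride transfer, may compete with 1,2-addition. The fallback replaces carbonyl addition by a palladium-catalysed acyl coupling with a non-basic organozinc; it sets out from aldehyde 6 and comes back at ketone 10, so that alcohol 9 and step 6 drop out. The carboxylic acid F7, made by the Pinnick oxidation described above, is converted with EtSH, EDC·HCl and DMAP in CH2Cl2 into S-ethyl 5-(methoxymethoxy)-6-[4-(methoxymethoxy)phenyl]-4-oxo-4H-pyran-2-carbothioate F15. Fukuyama coupling of F15 with (4-methylpent-3-enyl)zinc bromide F16 (from 7 with Zn dust and LiCl in THF) under PdCl2(PPh3)2 in toluene/THF at rt should give 10. The organozinc does not add to pyranones or ketones, so acyl substitution at the thioester is the only C–C bond formation expected.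

Further compounds
F1 | step 10 | 1-(2,6-dihydroxy-4-methoxyphenyl)ethanone (purchased) | CC(=O)c1c(O)cc(OC)cc1O
F2 | step 10 | 1-[2-hydroxy-4-methoxy-6-(3-methylbut-2-enyloxy)phenyl]ethanone | CC(=O)c1c(O)cc(OC)cc1OCC=C(C)C
F3 | step 10 | 4-(methoxymethoxy)benzaldehyde (purchased) | COCOc1ccc(C=O)cc1
F4 | step 10 | (E)-1-[2-hydroxy-4-methoxy-6-(3-methylbut-2-enyloxy)phenyl]-3-[4-(methoxymethoxy)phenyl]prop-2-en-1-one | COCOc1ccc(/C=C/C(=O)c2c(O)cc(OC)cc2OCC=C(C)C)cc1
F5 | step 10 | 3-hydroxy-7-methoxy-2-[4-(methoxymethoxy)phenyl]-5-(3-methylbut-2-enyloxy)-4H-chromen-4-one | COCOc1ccc(-c2oc3cc(OC)cc(OCC=C(C)C)c3c(=O)c2O)cc1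
F6 | step 10 | 7-methoxy-3-(methoxymethoxy)-2-[4-(methoxymethoxy)phenyl]-5-(3-methylbut-2-enyloxy)-4H-chromen-4-one | COCOc1ccc(-c2oc3cc(OC)cc(OCC=C(C)C)c3c(=O)c2OCOC)cc1
F7 | step 7 | 5-(methoxymethoxy)-6-[4-(methoxymethoxy)phenyl]-4-oxo-4H-pyran-2-carboxylic acid | O=C(O)c1cc(=O)c(OCOC)c(-c2ccc(OCOC)cc2)o1
F8 | step 7 | isobutyl carbonic mixed anhydride of F7 | CC(C)COC(=O)OC(=O)c1cc(=O)c(OCOC)c(-c2ccc(OCOC)cc2)o1
F9 | step 7 | 6-(diazoacetyl)-3-(methoxymethoxy)-2-[4-(methoxymethoxy)phenyl]-4H-pyran-4-one | [N-]=[N+]=CC(=O)c1cc(=O)c(OCOC)c(-c2ccc(OCOC)cc2)o1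
F10 | step 7 | pyranylketene, 2-{5-(methoxymethoxy)-6-[4-(methoxymethoxy)phenyl]-4-oxo-4H-pyran-2-yl}ethen-1-one | O=C=Cc1cc(=O)c(OCOC)c(-c2ccc(OCOC)cc2)o1
F11 | step 7 | rac-3-methoxy-4-{5-(methoxymethoxy)-6-[4-(methoxymethoxy)phenyl]-4-oxo-4H-pyran-2-yl}cyclobut-2-en-1-one | COC1=CC(=O)C1c1cc(=O)c(OCOC)c(-c2ccc(OCOC)cc2)o1
F12 | step 7 | (E)-3-methoxy-4-{5-(methoxymethoxy)-6-[4-(methoxymethoxy)phenyl]-4-oxo-4H-pyran-2-yl}buta-1,3-dien-1-one | O=C=C/C(OC)=C\c1cc(=O)c(OCOC)c(-c2ccc(OCOC)cc2)o1
F13 | step 7 | rac-7-methoxy-3-(methoxymethoxy)-2-[4-(methoxymethoxy)phenyl]-4aH-chromene-4,5-dione | COC1=CC(=O)C2C(=O)C(OCOC)=C(c3ccc(OCOC)cc3)OC2=C1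
F14 | step 7 | 5-hydroxy-7-methoxy-3-(methoxymethoxy)-2-[4-(methoxymethoxy)phenyl]-4H-chromen-4-one | COc1cc(O)c2c(=O)c(OCOC)c(-c3ccc(OCOC)cc3)oc2c1
F15 | step 5 | S-ethyl 5-(methoxymethoxy)-6-[4-(methoxymethoxy)phenyl]-4-oxo-4H-pyran-2-carbothioate | CCSC(=O)c1cc(=O)c(OCOC)c(-c2ccc(OCOC)cc2)o1
F16 | step 5 | (4-methylpent-3-enyl)zinc bromide | CC(C)=CCC[Zn]Br
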